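**Retrosynthetic overview**
1. Target 21 is the closed lactol form of keto acid 20. The lactol ring therefore forms last and on its own, and C3 follows C4 under thermodynamic control.
2. The key disconnection is C3–C4. A secondary benzylic radical from racemic chloride 17 meets a chiral acyl-nickel species from acid chloride 18. This enantioconvergent reductive coupling joins the two halves and sets C4.
3. West benzene ring: Diels–Alder benzannulation of Brassard-type diene 13 (from 11) with chloro-ynoate 15 (from 14).
4. East benzene ring: Michael–Claisen union of 1 and 2, dehydrogenation, then Kolbe–Schmitt carboxylation. The glycolate linker comes from 7.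
5. Ring order: east benzene ring, west benzene ring, lactol ring.

Assumption: C3 is a hemiketal carbon that equilibrates through open keto acid 20, so 3R is taken as the thermodynamic result of 4S; the ligand antipode in step 10 is defined as the one that gives the 4S ketone, with the sense checked on the first run.

**Step 1**
Reactants: 1 pentan-3-one; 2 methyl (E)-but-2-enoate
Product: 4 2,4,5-trimethylcyclohexane-1,3-dione (diastereomer mixture), via keto ester Michael adduct 3 (not isolated)
Conditions: KOt-Bu (1.2 equiv), THF, 0 °C to reflux; then 2 M HCl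
Reagents that add atoms: none
Why: Tandem Michael addition–Claisen (Dieckmann-type) cyclisation, in which the enolate of 1 adds to the β-carbon of 2, the other α-carbon of the ketone closes on the ester, and the stable dione enolate drives the sequence; the three stereocentres vanish in step 2.

**Step 2**
Reactants: 4 2,4,5-trimethylcyclohexane-1,3-dione
Product: 5 2,4,5-trimethylbenzene-1,3-diol
Conditions: 10% Pd/C, mesitylene, reflux, N2 sweep
Reagents that add atoms: none
Why: Catalytic dehydrogenative aromatisation of a cyclohexane-1,3-dione to the resorcinol, driven by aromaticity and by removal of H2.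

**Step 3**
Reactants: 5 2,4,5-trimethylbenzene-1,3-diol
Product: 6 2,4-dihydroxy-3,5,6-trimethylbenzoic acid
Conditions: KHCO3 (5 equiv), CO2 (1 atm), glycerol, 140 °C; then cold 2 M HCl
Reagents that add atoms: carbon dioxide, O=C=O
Why: Kolbe–Schmitt carboxylation of an electron-rich resorcinol, with no regiochemical choice because the only free ring position is ortho to one hydroxyl and para to the other.

**Step 4**
Reactants: 6 2,4-dihydroxy-3,5,6-trimethylbenzoic acid; 7 methyl bromoacetate
Product: 9 2-methoxy-2-oxoethyl 2,4-bis(benzyloxy)-3,5,6-trimethylbenzoate, via diphenol glycolate ester 8 (not isolated)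
Conditions: KHCO3 (1.1 equiv), 7 (1.05 equiv), DMF, rt; then BnBr (2.5 equiv), K2CO3 (3 equiv), 60 °C
Reagents that add atoms: benzyl bromide, BrCc1ccccc1
Why: Chemoselective SN2 O-alkylation, since hydrogencarbonate ionises only the carboxylic acid so that 7 alkylates the carboxylate, followed by Williamson etherification of both phenols once carbonate and BnBr are added.

**Step 5**
Reactants: 9 2-methoxy-2-oxoethyl 2,4-bis(benzyloxy)-3,5,6-trimethylbenzoate
Product: 10 {[2,4-bis(benzyloxy)-3,5,6-trimethylbenzoyl]oxy}acetic acid
Conditions: LiOH (1.2 equiv), THF/H2O 3:1, 0 °C; then 1 M HCl to pH 3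
Reagents that add atoms: lithium hydroxide, [Li+].[OH-]
Why: Chemoselective saponification, because hydroxide attacks the unhindered, inductively activated methyl ester while the aroyl ester with two ortho substituents is shielded in the manner of a mesitoate.

**Step 6**
Reactants: 11 methyl pent-2-ynoate
Product: 12 methyl (E)-3-methoxypent-2-enoate
Conditions: NaOMe (0.2 equiv), MeOH, reflux
Reagents that add atoms: methanol, CO
Why: Base-catalysed oxa-Michael addition of methanol to the ynoate, which equilibrates to the more stable E β-methoxy enoate.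

**Step 7**
Reactants: 12 methyl (E)-3-methoxypent-2-enoate
Product: 13 1,3-dimethoxy-1-(trimethylsilyloxy)penta-1,3-diene (double-bond isomer mixture)
Conditions: LiN(iPr)2 (1.1 equiv), THF, −78 °C; Me3SiCl (1.3 equiv), −78 °C to rt
Reagents that add atoms: chlorotrimethylsilane, C[Si](C)(C)Cl
Why: Carbonyl-directed γ-deprotonation of the CH2 group that lies cis to the ester, followed by O-silylation, which is the standard preparation of Brassard-type dienes.

**Step 8**
Reactants: 14 3-chlorobut-1-yne (racemic)
Product: 15 benzyl 4-chloropent-2-ynoate (racemic)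
Conditions: MeLi (1.0 equiv), Et2O, −60 °C; ClCO2Bn (1.1 equiv), −60 to −20 °C
Reagents that add atoms: benzyl chloroformate, O=C(Cl)OCc1ccccc1
Why: Low-temperature deprotonation of the terminal alkyne C–H and C-acylation with a chloroformate, the way 4-chlorobut-2-ynoates are made, with the propargylic chloride untouched at this temperature.

**Step 9**
Reactants: 13 1,3-dimethoxy-1-(trimethylsilyloxy)penta-1,3-diene (1.5 equiv); 15 benzyl 4-chloropent-2-ynoate
Product: 17 benzyl 2-(1-chloroethyl)-6-hydroxy-4-methoxy-3-methylbenzoate (racemic), via cyclohexadiene cycloadduct 16 (not isolated)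
Conditions: toluene, 100 °C, sealed tube, 24 h; then 1 M HCl, THF, 0 °C
Reagents that add atoms: none
Why: Diels–Alder benzannulation in which the most nucleophilic diene terminus (CH–CH3) bonds to the β-carbon of the ynoate and the ketene acetal carbon bonds to the α-carbon, so that loss of methanol and desilylation give the arene with OH, H, OMe, Me and CHClMe in the required order; the chloride is meta to both oxygens and so does not ionise readily.

**Step 10**
Reactants: 10 {[2,4-bis(benzyloxy)-3,5,6-trimethylbenzoyl]oxy}acetic acid; 17 benzyl 2-(1-chloroethyl)-6-hydroxy-4-methoxy-3-methylbenzoate (racemic, 1.5 equiv)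
Product: 19 benzyl 2-[(2S)-4-{[2,4-bis(benzyloxy)-3,5,6-trimethylbenzoyl]oxy}-3-oxobutan-2-yl]-6-hydroxy-4-methoxy-3-methylbenzoate, via acid chloride 18 (not isolated)
Conditions: (COCl)2, cat. DMF, CH2Cl2, 0 °C to rt, evaporate; then 17, NiCl2(dme) (10 mol%), C2-symmetric 2,2'-(propane-2,2-diyl)bis(4-phenyl-4,5-dihydrooxazole) (22 mol%, antipode giving (S)-19), Mn powder (3 equiv), 2,6-dimethylbenzoic acid (0.75 equiv), 3 Å MS, DMA/THF 3:7, 20 °C, 24 h
Reagents that add atoms: none
Why: Proposed new method: the closest known reaction type is the nickel-catalysed enantioconvergent reductive acyl cross-coupling of racemic secondary benzylic chlorides with acid chlorides, extended here to a chloride with two ortho substituents and to two complete halves of the target; monovalent nickel abstracts chlorine from either enantiomer of 17 to give one planar benzylic radical, the chiral bis(oxazoline) acyl complex of divalent nickel formed from 18 captures it (favoured by the slow dimerisation of so hindered a radical, the unhindered primary acyl partner and possible coordination of the neighbouring ester carbonyl), and reductive elimination from trivalent nickel forms C3–C4 and sets C4 as S under base-free conditions that neither enolise the ketone nor acylate the chelated phenol.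

**Step 11**
Reactants: 19 benzyl 2-[(2S)-4-{[2,4-bis(benzyloxy)-3,5,6-trimethylbenzoyl]oxy}-3-oxobutan-2-yl]-6-hydroxy-4-methoxy-3-methylbenzoate
Product: 21 [(3R,4S)-3,8-dihydroxy-6-methoxy-4,5-dimethyl-1-oxo-3,4-dihydro-1H-isochromen-3-yl]methyl 2,4-dihydroxy-3,5,6-trimethylbenzoate, via open keto acid 20 (not isolated)
Conditions: H2 (1 atm), 10% Pd/C, EtOAc, rt; filter, let stand at rt
Reagents that add atoms: none
Why: Neutral hydrogenolysis removes the benzyl ester and both benzyl ethers without touching C4, and ring–chain tautomerism of the activated α-acyloxy ketone with the free acid closes the lactol, where C3 settles as R under thermodynamic control because the 4-methyl is pseudoaxial (avoiding peri strain with the 5-methyl), the anomeric OH is axial and trans to it, and the CH2O-acyl group is equatorial.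

**Compound list**
1 | pentan-3-one | CCC(=O)CC | starting material
2 | methyl (E)-but-2-enoate | C/C=C/C(=O)OC | starting material
3 | methyl 3,4-dimethyl-5-oxoheptanoate (diastereomer mixture, not isolated) | CCC(=O)C(C)C(C)CC(=O)OC | intermediate
4 | 2,4,5-trimethylcyclohexane-1,3-dione (diastereomer mixture) | CC1C(=O)CC(C)C(C)C1=O | intermediate
5 | 2,4,5-trimethylbenzene-1,3-diol | Cc1cc(O)c(C)c(O)c1C | intermediate
6 | 2,4-dihydroxy-3,5,6-trimethylbenzoic acid | Cc1c(C)c(C(=O)O)c(O)c(C)c1O | intermediate
7 | methyl bromoacetate | COC(=O)CBr | starting material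
8 | 2-methoxy-2-oxoethyl 2,4-dihydroxy-3,5,6-trimethylbenzoate (not isolated) | COC(=O)COC(=O)c1c(C)c(C)c(O)c(C)c1O | intermediate
9 | 2-methoxy-2-oxoethyl 2,4-bis(benzyloxy)-3,5,6-trimethylbenzoate | COC(=O)COC(=O)c1c(C)c(C)c(OCc2ccccc2)c(C)c1OCc1ccccc1 | intermediate
10 | {[2,4-bis(benzyloxy)-3,5,6-trimethylbenzoyl]oxy}acetic acid | OC(=O)COC(=O)c1c(C)c(C)c(OCc2ccccc2)c(C)c1OCc1ccccc1 | intermediate
11 | methyl pent-2-ynoate | CCC#CC(=O)OC | starting material
12 | methyl (E)-3-methoxypent-2-enoate | CC/C(OC)=C\C(=O)OC | intermediate
13 | 1,3-dimethoxy-1-(trimethylsilyloxy)penta-1,3-diene (double-bond isomer mixture) | CC=C(OC)C=C(OC)O[Si](C)(C)C | intermediate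
14 | 3-chlorobut-1-yne (racemic) | CC(Cl)C#C | starting material
15 | benzyl 4-chloropent-2-ynoate (racemic) | CC(Cl)C#CC(=O)OCc1ccccc1 | intermediate
16 | benzyl 2-(1-chloroethyl)-4,6-dimethoxy-3-methyl-6-(trimethylsilyloxy)cyclohexa-1,4-diene-1-carboxylate (isomer mixture, not isolated) | COC1=CC(OC)(O[Si](C)(C)C)C(C(=O)OCc2ccccc2)=C(C(C)Cl)C1C | intermediate
17 | benzyl 2-(1-chloroethyl)-6-hydroxy-4-methoxy-3-methylbenzoate (racemic) | COc1cc(O)c(C(=O)OCc2ccccc2)c(C(C)Cl)c1C | intermediate
18 | {[2,4-bis(benzyloxy)-3,5,6-trimethylbenzoyl]oxy}acetyl chloride (not isolated) | O=C(Cl)COC(=O)c1c(C)c(C)c(OCc2ccccc2)c(C)c1OCc1ccccc1 | intermediate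
19 | benzyl 2-[(2S)-4-{[2,4-bis(benzyloxy)-3,5,6-trimethylbenzoyl]oxy}-3-oxobutan-2-yl]-6-hydroxy-4-methoxy-3-methylbenzoate | COc1cc(O)c(C(=O)OCc2ccccc2)c(c1C)[C@H](C)C(=O)COC(=O)c1c(C)c(C)c(OCc2ccccc2)c(C)c1OCc1ccccc1 | intermediate
20 | 2-[(2S)-4-[(2,4-dihydroxy-3,5,6-trimethylbenzoyl)oxy]-3-oxobutan-2-yl]-6-hydroxy-4-methoxy-3-methylbenzoic acid (not isolated) | COc1cc(O)c(C(=O)O)c(c1C)[C@H](C)C(=O)COC(=O)c1c(C)c(C)c(O)c(C)c1O | intermediate
21 | [(3R,4S)-3,8-dihydroxy-6-methoxy-4,5-dimethyl-1-oxo-3,4-dihydro-1H-isochromen-3-yl]methyl 2,4-dihydroxy-3,5,6-trimethylbenzoate (CNP0157156.2) | COc1cc(O)c2c(c1C)[C@H](C)[C@](O)(COC(=O)c1c(C)c(C)c(O)c(C)c1O)OC2=O | target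

**Total step count:** 11.
**Longest linear sequence:** 7 (steps 1, 2, 3, 4, 5, 10, 11).

**Three steps most likely to fail**

Step 10. The benzylic radical carries two ortho substituents, so its capture by nickel may be slow or poorly enantioselective. The fallback sets out from 17 and 10 and comes back at 19.
- DBU in toluene at 80 °C eliminates HCl from 17 to give the styrene benzyl 2-ethenyl-6-hydroxy-4-methoxy-3-methylbenzoate F1.
- DCC (0.5 equiv) in CH2Cl2 converts 10 into {[2,4-bis(benzyloxy)-3,5,6-trimethylbenzoyl]oxy}acetic anhydride F2.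
- The two are joined by copper hydride-catalysed enantioselective hydroacylation (Cu(OAc)2, the Ph-BPE antipode that gives S, (MeO)2MeSiH, THF, rt). Here a closed-shell benzylic copper species formed by hydrocupration is acylated in place of a radical. The phenol is silylated in passing and freed again on work-up.

Step 9. The benzylic chloride may lactonise onto the neighbouring ester at the temperature the cycloaddition needs. The fallback sets out from 13 and comes back at 19, and it makes use of that lactonisation.
- Methyl propiolate is deprotonated with LiN(iPr)2 at −78 °C, treated with acetaldehyde and quenched with Me3SiCl. This gives methyl 4-(trimethylsilyloxy)pent-2-ynoate F3.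
- F3 is heated with 13 (neat, 130 °C) and worked up with acid to give the phthalide 7-hydroxy-5-methoxy-3,4-dimethyl-2-benzofuran-1(3H)-one F4.
- 33% HBr in AcOH at rt opens the benzylic C–O bond to give 2-(1-bromoethyl)-6-hydroxy-4-methoxy-3-methylbenzoic acid F5.
- Benzyl 2,2,2-trichloroacetimidate in CH2Cl2 esterifies F5 without base to give benzyl 2-(1-bromoethyl)-6-hydroxy-4-methoxy-3-methylbenzoate F6. F6 takes the place of 17 in step 10.

Step 1. The Michael addition to a β-substituted enoate is slow, and γ-deprotonation of 2 competes. The fallback sets out from 1 and comes back at 4.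
- 1 is condensed with morpholine (cat. TsOH, toluene, water separator) to give the enamine 4-(pent-2-en-3-yl)morpholine F7.
- F7 is heated with (E)-but-2-enoyl chloride in toluene. N-acylation, a [3,3]-sigmatropic shift and ring closure build the six-membered ring, and aqueous HCl hydrolyses the product to 4.

**Further compounds**
F1 | step 10 | benzyl 2-ethenyl-6-hydroxy-4-methoxy-3-methylbenzoate | COc1cc(O)c(C(=O)OCc2ccccc2)c(C=C)c1C
F2 | step 10 | {[2,4-bis(benzyloxy)-3,5,6-trimethylbenzoyl]oxy}acetic anhydride | O=C(COC(=O)c1c(C)c(C)c(OCc2ccccc2)c(C)c1OCc1ccccc1)OC(=O)COC(=O)c1c(C)c(C)c(OCc2ccccc2)c(C)c1OCc1ccccc1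
F3 | step 9 | methyl 4-(trimethylsilyloxy)pent-2-ynoate (racemic) | CC(O[Si](C)(C)C)C#CC(=O)OC
F4 | step 9 | 7-hydroxy-5-methoxy-3,4-dimethyl-2-benzofuran-1(3H)-one (racemic) | COc1cc(O)c2C(=O)OC(C)c2c1C
F5 | step 9 | 2-(1-bromoethyl)-6-hydroxy-4-methoxy-3-methylbenzoic acid (racemic) | COc1cc(O)c(C(=O)O)c(C(C)Br)c1C
F6 | step 9 | benzyl 2-(1-bromoethyl)-6-hydroxy-4-methoxy-3-methylbenzoate (racemic) | COc1cc(O)c(C(=O)OCc2ccccc2)c(C(C)Br)c1C
F7 | step 1 | 4-(pent-2-en-3-yl)morpholine | CCC(=CC)N1CCOCC1
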